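**Strategy**

The pyran ring of the flavan half is traced back to an indane. Oxygen O1 is inserted between C8a of ring A and the phenyl-bearing carbon C2 by Criegee (Hock-type) rearrangement of a 1-phenylindan-1-yl hydroperoxide: in one operation the five-membered carbocycle becomes the six-membered 2-phenyl-4H-chromene, so ring A needs only three oxygens at the outset. The step exploits the aryl ether bond O1–C8a next to the C8 methoxy group, a donor that makes ring A migrate in preference to phenyl. Asymmetric hydrogenation of the enol ether then sets C2, and C4 is joined to the symmetrical chalcone ring by trans-selective Friedel–Crafts addition to the quinone methide of the 7-hydroxyflavan.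

Key step: step 6

Remark: flavan locants (O1, C2 to C8a; ring A = benzo ring) are used for the corresponding atoms of all precursors; in step 7 the ligand antipode that delivers the (2R) flavan is to be used.

**Route**

Step 1
Reactants: 1 4-hydroxy-2,5-dimethoxybenzaldehyde
Product: 2 2,5-dimethoxy-4-[(triisopropylsilyl)oxy]benzaldehyde
Conditions: TIPSCl, imidazole, DMF, rt
Reagents that add atoms: triisopropylsilyl chloride, CC(C)[Si](Cl)(C(C)C)C(C)C
Why: Imidazole-promoted O-silylation masks the only acidic OH as a bulky aryl TIPS ether, which should outlast the Lewis acid, Grignard, peroxide and hydrogenation steps and come off with fluoride.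

Step 2
Reactants: 2 2,5-dimethoxy-4-[(triisopropylsilyl)oxy]benzaldehyde; 3 Meldrum's acid (2,2-dimethyl-1,3-dioxane-4,6-dione)
Product: 5 5-{2,5-dimethoxy-4-[(triisopropylsilyl)oxy]benzyl}-2,2-dimethyl-1,3-dioxane-4,6-dione, via arylidene 4 (not isolated)
Conditions: Hantzsch ester (diethyl 2,6-dimethyl-1,4-dihydropyridine-3,5-dicarboxylate), L-proline (20 mol%), EtOH, rt
Reagents that add atoms: none
Why: Knoevenagel condensation gives the arylidene, which the Hantzsch ester should reduce in the same flask by conjugate hydride transfer (one-pot reductive alkylation of Meldrum's acid).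

Step 3
Reactants: 5 5-{2,5-dimethoxy-4-[(triisopropylsilyl)oxy]benzyl}-2,2-dimethyl-1,3-dioxane-4,6-dione
Product: 7 4,7-dimethoxy-6-[(triisopropylsilyl)oxy]indan-1-one, via keto acid 6 (not isolated)
Conditions: Sc(O3SCF3)3 (10 mol%), MeNO2, 100 °C
Reagents that add atoms: none
Why: Intramolecular Friedel–Crafts acylation of a benzyl Meldrum's acid with loss of acetone and CO2; only one ring position ortho to the side chain carries hydrogen (the other carries OMe) and it is activated by its neighbouring methoxy group, so a single indanone is expected.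

Step 4
Reactants: 7 4,7-dimethoxy-6-[(triisopropylsilyl)oxy]indan-1-one; 8 phenylmagnesium bromide
Product: 9 racemic 4,7-dimethoxy-1-phenyl-6-[(triisopropylsilyl)oxy]indan-1-ol
Conditions: PhMgBr, LaCl3·2LiCl, THF, 0 °C; aq. NH4Cl
Reagents that add atoms: none
Why: Grignard 1,2-addition, with LaCl3·2LiCl to suppress enolisation of the hindered, electron-rich ketone; the carbinol centre is racemic, which is of no consequence because it becomes sp2 in step 6.

Step 5
Reactants: 9 racemic 4,7-dimethoxy-1-phenyl-6-[(triisopropylsilyl)oxy]indan-1-ol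
Product: 10 racemic 1-hydroperoxy-4,7-dimethoxy-1-phenyl-6-[(triisopropylsilyl)oxy]indane
Conditions: H2O2 (50% aq.), H2SO4 (cat.), THF, 0 °C
Reagents that add atoms: hydrogen peroxide, OO
Why: SN1 perhydrolysis: acid ionises the tertiary, doubly benzylic alcohol and the cation is captured by H2O2, the standard preparation of tertiary benzylic hydroperoxides.

Step 6
Reactants: 10 racemic 1-hydroperoxy-4,7-dimethoxy-1-phenyl-6-[(triisopropylsilyl)oxy]indane
Product: 13 5,8-dimethoxy-2-phenyl-7-[(triisopropylsilyl)oxy]-4H-chromene, via trifluoroperacetate 11 (not isolated), via chromanylium trifluoroacetate 12 (not isolated)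
Conditions: (CF3CO)2O, 2,6-lutidine, CH2Cl2, −40 to 0 °C
Reagents that add atoms: none
Why: Acylation of the hydroperoxide gives perester 11, whose O–O bond ionises with concerted 1,2-shift of the ring A carbon (the future C8a) from the carbinol carbon to the proximal oxygen, so that O1 is inserted into the C–aryl bond and the indane becomes the 2-phenylchroman-2-ylium ion 12, which 2,6-lutidine deprotonates at C3 to the 4H-chromene. The closest known reaction type is the Criegee rearrangement of tertiary benzylic peresters, that is, the Hock rearrangement of cumene-type hydroperoxides stopped at the oxocarbenium stage. The pyran ring is not closed from an open chain; it forms by enlargement of the five-membered carbocycle through a three-centre bridged (phenonium-like) transition state in which the migrating C–C bond is antiperiplanar to the O–O bond. No stereocentre is formed, the racemic carbinol centre becoming the sp2 carbon C2. The step needs migration of ring A in preference to phenyl, which should be secured by the methoxy group ortho to the migrating carbon (the C8 OMe, a donor to the bridged cation), by the absence of donors on phenyl and by the relief of strain on going from a five- to a six-membered ring; the buffered, non-aqueous medium should prevent hydrolysis of 12 to the open hydroxy ketone and spare the TIPS ether.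

Step 7
Reactants: 13 5,8-dimethoxy-2-phenyl-7-[(triisopropylsilyl)oxy]-4H-chromene
Product: 14 (2R)-5,8-dimethoxy-2-phenyl-7-[(triisopropylsilyl)oxy]chroman
Conditions: [Ir(cod)(L)]B(ArF)4 (2 mol%), H2 (50 bar), CH2Cl2, rt; L = 2-phenyl-5,6,7,8-tetrahydroquinolin-8-yl di-tert-butylphosphinite (enantiomer giving the (2R) flavan), cod = 1,5-cyclooctadiene, ArF = 3,5-(CF3)2C6H3
Reagents that add atoms: none
Why: Iridium-catalysed asymmetric hydrogenation of a 2-aryl-4H-chromene (a cyclic trisubstituted enol ether) with a chiral P,N ligand is a known route to 2-arylchromans; the catalyst adds H2 to one face of C2=C3 and so should set C2 as R.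

Step 8
Reactants: 14 (2R)-5,8-dimethoxy-2-phenyl-7-[(triisopropylsilyl)oxy]chroman
Product: 15 (2R)-5,8-dimethoxy-2-phenylchroman-7-ol
Conditions: Bu4NF, THF, 0 °C; aq. NH4Cl
Reagents that add atoms: none
Why: Fluoride cleaves the Si–O bond of the aryl silyl ether without touching the benzylic C2–O1 bond or the methyl ethers.

Step 9
Reactants: 16 1-(2,6-dihydroxy-4-methoxyphenyl)ethanone; 17 benzaldehyde
Product: 18 (E)-1-(2,6-dihydroxy-4-methoxyphenyl)-3-phenylprop-2-en-1-one (2',6'-dihydroxy-4'-methoxychalcone)
Conditions: KOH (50% aq.), EtOH, rt; then cold dil. HCl to pH 5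
Reagents that add atoms: none
Why: Claisen–Schmidt aldol condensation; the strong base holds the product as its phenolate, which disfavours oxa-Michael closure to the flavanone, and E1cB dehydration to the conjugated enone should give the E alkene.

Step 10
Reactants: 15 (2R)-5,8-dimethoxy-2-phenylchroman-7-ol; 18 (E)-1-(2,6-dihydroxy-4-methoxyphenyl)-3-phenylprop-2-en-1-one
Product: 20 (E)-1-{2,6-dihydroxy-3-[(2R,4R)-7-hydroxy-5,8-dimethoxy-2-phenylchroman-4-yl]-4-methoxyphenyl}-3-phenylprop-2-en-1-one (2,4-trans), via quinone methide 19 (not isolated)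
Conditions: DDQ (1.0 equiv), CH2Cl2, −40 °C; then 18 (3 equiv), CF3CO2H (cat.), −40 to 0 °C
Reagents that add atoms: none
Why: DDQ removes hydride from C4, para to the free 7-OH, to give the quinone methide (a flavan-4-yl cation equivalent), and acid-catalysed 1,6-addition (Friedel–Crafts alkylation) of the chalcone through C3' (C3' and C5' are equivalent) should occur pseudo-axially on the half-chair with the 2-phenyl group pseudo-equatorial, giving the 2,4-trans (4R) product, which is also the more stable isomer because the 4-aryl group avoids the peri 5-OMe.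

**Compound list**

1 | 4-hydroxy-2,5-dimethoxybenzaldehyde | COc1cc(C=O)c(OC)cc1O | starting material
2 | 2,5-dimethoxy-4-[(triisopropylsilyl)oxy]benzaldehyde | COc1cc(C=O)c(OC)cc1O[Si](C(C)C)(C(C)C)C(C)C | intermediate
3 | Meldrum's acid (2,2-dimethyl-1,3-dioxane-4,6-dione) | CC1(C)OC(=O)CC(=O)O1 | starting material
4 | 5-{2,5-dimethoxy-4-[(triisopropylsilyl)oxy]benzylidene}-2,2-dimethyl-1,3-dioxane-4,6-dione | COc1cc(C=C2C(=O)OC(C)(C)OC2=O)c(OC)cc1O[Si](C(C)C)(C(C)C)C(C)C | intermediate
5 | 5-{2,5-dimethoxy-4-[(triisopropylsilyl)oxy]benzyl}-2,2-dimethyl-1,3-dioxane-4,6-dione | COc1cc(CC2C(=O)OC(C)(C)OC2=O)c(OC)cc1O[Si](C(C)C)(C(C)C)C(C)C | intermediate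
6 | 4,7-dimethoxy-1-oxo-6-[(triisopropylsilyl)oxy]indane-2-carboxylic acid | O=C(O)C1Cc2c(OC)cc(O[Si](C(C)C)(C(C)C)C(C)C)c(OC)c2C1=O | intermediate
7 | 4,7-dimethoxy-6-[(triisopropylsilyl)oxy]indan-1-one | COc1cc(O[Si](C(C)C)(C(C)C)C(C)C)c(OC)c2C(=O)CCc12 | intermediate
8 | phenylmagnesium bromide | Br[Mg]c1ccccc1 | starting material
9 | racemic 4,7-dimethoxy-1-phenyl-6-[(triisopropylsilyl)oxy]indan-1-ol | COc1cc(O[Si](C(C)C)(C(C)C)C(C)C)c(OC)c2c1CCC2(O)c1ccccc1 | intermediate
10 | racemic 1-hydroperoxy-4,7-dimethoxy-1-phenyl-6-[(triisopropylsilyl)oxy]indane | COc1cc(O[Si](C(C)C)(C(C)C)C(C)C)c(OC)c2c1CCC2(OO)c1ccccc1 | intermediate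
11 | racemic 4,7-dimethoxy-1-phenyl-6-[(triisopropylsilyl)oxy]indan-1-yl trifluoroperacetate | COc1cc(O[Si](C(C)C)(C(C)C)C(C)C)c(OC)c2c1CCC2(OOC(=O)C(F)(F)F)c1ccccc1 | intermediate
12 | 5,8-dimethoxy-2-phenyl-7-[(triisopropylsilyl)oxy]chroman-2-ylium trifluoroacetate (cyclic oxocarbenium ion pair) | COc1cc(O[Si](C(C)C)(C(C)C)C(C)C)c(OC)c2[O+]=C(c3ccccc3)CCc12.[O-]C(=O)C(F)(F)F | intermediate
13 | 5,8-dimethoxy-2-phenyl-7-[(triisopropylsilyl)oxy]-4H-chromene | COc1cc(O[Si](C(C)C)(C(C)C)C(C)C)c(OC)c2OC(c3ccccc3)=CCc12 | intermediate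
14 | (2R)-5,8-dimethoxy-2-phenyl-7-[(triisopropylsilyl)oxy]chroman | C1C[C@H](c2ccccc2)Oc2c(OC)c(O[Si](C(C)C)(C(C)C)C(C)C)cc(OC)c21 | intermediate
15 | (2R)-5,8-dimethoxy-2-phenylchroman-7-ol | C1C[C@H](c2ccccc2)Oc2c(OC)c(O)cc(OC)c21 | intermediate
16 | 1-(2,6-dihydroxy-4-methoxyphenyl)ethanone | CC(=O)c1c(O)cc(OC)cc1O | starting material
17 | benzaldehyde | O=Cc1ccccc1 | starting material
18 | (E)-1-(2,6-dihydroxy-4-methoxyphenyl)-3-phenylprop-2-en-1-one | COc1cc(O)c(C(=O)/C=C/c2ccccc2)c(O)c1 | intermediate
19 | (2R)-5,8-dimethoxy-2-phenyl-2,3-dihydro-7H-chromen-7-one (para-quinone methide) | O=C1C=C(OC)C2=CC[C@H](c3ccccc3)OC2=C1OC | intermediate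
20 | (E)-1-{2,6-dihydroxy-3-[(2R,4R)-7-hydroxy-5,8-dimethoxy-2-phenylchroman-4-yl]-4-methoxyphenyl}-3-phenylprop-2-en-1-one | COc1cc(O)c(C(=O)/C=C/c2ccccc2)c(O)c1[C@H]1C[C@H](c2ccccc2)Oc2c(OC)c(O)cc(OC)c21 | target

**Step count and risks**

Total: 10 steps. Longest linear sequence: 9 steps (steps 1 to 8 and step 10); step 9 is a one-step branch.

Step 6. What may go wrong: migration of phenyl instead of ring A, heterolysis of the C–O bond of the perester followed by elimination to the indene, or hydrolytic opening of the oxocarbenium ion to the acyclic hydroxy ketone. The fallback sets out from indanone 7 and inserts the oxygen before the phenyl group is introduced. Baeyer–Villiger oxidation (m-CPBA, CF3CO2H, CH2Cl2, 0 °C) with migration of the same aryl carbon should give 5,8-dimethoxy-7-[(triisopropylsilyl)oxy]chroman-2-one F1. Addition of PhLi (1 equiv, THF, −78 °C) to the lactone should then give 3-{2-hydroxy-3,6-dimethoxy-4-[(triisopropylsilyl)oxy]phenyl}-1-phenylpropan-1-one F2 (in equilibrium with its lactol). Acid-catalysed cyclodehydration (TsOH, toluene, reflux with removal of water) brings the route back at 13.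

Step 7. What may go wrong: poor facial selectivity in the hydrogenation, or acid-induced decomposition of the enol ether by the iridium hydride. The fallback sets out from 13. Mild hydrolysis (dil. HCl, THF) should give the hydroxy ketone F2 described above. Corey–Bakshi–Shibata reduction ((R)-2-methyl-CBS-oxazaborolidine, BH3·SMe2, THF) should give 2-[(3S)-3-hydroxy-3-phenylpropyl]-3,6-dimethoxy-5-[(triisopropylsilyl)oxy]phenol F3. Mitsunobu cyclisation (PPh3, DIAD, THF) with inversion at the carbinol carbon brings the route back at 14.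

Step 10. What may go wrong: over-oxidation by DDQ, tautomerisation of the quinone methide to the 2H-chromene with erosion of the C2 configuration under acid, self-condensation of the electron-rich flavan, or poor facial selectivity at C4. The fallback sets out from silyl ether 14 and separates oxidation from coupling. DDQ in the presence of 2-ethoxyethanol (CH2Cl2, rt) should give (2R)-4-(2-ethoxyethoxy)-5,8-dimethoxy-2-phenyl-7-[(triisopropylsilyl)oxy]chroman F4 (mixture at C4). BF3·OEt2 (CH2Cl2, −78 to −20 °C) then ionises F4 in the presence of chalcone 18 (3 equiv) to give the 7-O-triisopropylsilyl ether of the target, F5. Bu4NF buffered with AcOH (THF, 0 °C) brings the route back at 20.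

Further compounds
F1 | step 6 | 5,8-dimethoxy-7-[(triisopropylsilyl)oxy]chroman-2-one | O=C1CCc2c(OC)cc(O[Si](C(C)C)(C(C)C)C(C)C)c(OC)c2O1
F2 | step 6 | 3-{2-hydroxy-3,6-dimethoxy-4-[(triisopropylsilyl)oxy]phenyl}-1-phenylpropan-1-one | O=C(CCc1c(OC)cc(O[Si](C(C)C)(C(C)C)C(C)C)c(OC)c1O)c1ccccc1
F3 | step 7 | 2-[(3S)-3-hydroxy-3-phenylpropyl]-3,6-dimethoxy-5-[(triisopropylsilyl)oxy]phenol | O[C@@H](CCc1c(OC)cc(O[Si](C(C)C)(C(C)C)C(C)C)c(OC)c1O)c1ccccc1
F4 | step 10 | (2R)-4-(2-ethoxyethoxy)-5,8-dimethoxy-2-phenyl-7-[(triisopropylsilyl)oxy]chroman (mixture at C4) | CCOCCOC1C[C@H](c2ccccc2)Oc2c(OC)c(O[Si](C(C)C)(C(C)C)C(C)C)cc(OC)c21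
F5 | step 10 | 7-O-triisopropylsilyl ether of the target | COc1cc(O)c(C(=O)/C=C/c2ccccc2)c(O)c1[C@H]1C[C@H](c2ccccc2)Oc2c(OC)c(O[Si](C(C)C)(C(C)C)C(C)C)cc(OC)c21
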